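The earlier runs and the new flask are simulated from invented constants, and the scatter is random.

Look into the vessel and count what stays in it, not what comes out: minus the natural logarithm of the fraction of racemate left, the measure of a pseudo-first-order loss, which I call the log left.

the same everywhere: free catalyst 58 µM
- north-west: left-handed substrate 0.020 M; right-handed substrate 0.020 M; coupling partner 0.054 M; run made earlier
- north: left-handed substrate 0.020 M; right-handed substrate 0.020 M; coupling partner 0.12 M; run made earlier
- west: left-handed substrate 0.010 M; right-handed substrate 0.010 M; coupling partner 0.080 M; run made earlier
- flask: left-handed substrate 0.020 M; right-handed substrate 0.020 M; coupling partner 0.0800 M; time 8.0 min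

| run | time / min | left-handed product / % | right-handed product / % |
|---|---|---|---|
| north-west | 0.417 | 2 | 0 |
| north-west | 1.33 | 6 | 3 |
| north-west | 2.50 | 7 | 0 |
| north-west | 4.00 | 12 | 5 |
| north-west | 5.00 | 12 | 1 |
| north-west | 6.00 | 9 | 4 |
| north | 0.500 | 9 | 1 |
| north | 0.833 | 13 | 6 |
| north | 1.33 | 19 | 6 |
| north | 2.50 | 19 | 6 |
| north | 4.00 | 17 | 9 |
| north | 6.00 | 20 | 9 |
| west | 0.500 | 2 | 3 |
| west | 1.50 | 11 | 1 |
| west | 3.00 | 17 | 5 |
| west | 5.00 | 19 | 7 |
| west | 6.00 | 15 | 5 |

(standard deviation of a reading: 2 percentage points)

- free catalyst is single-handed; left-handed substrate and right-handed substrate are mirror images of each other, charged as a racemate, each of them at the stated concentration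
- an excess is the difference of the two amounts in percent of their sum
- an excess is below zero if the other one leads

1. excess of left-handed product over right-handed product in the product at 25 s
2. excess of left-handed product over right-handed product in the product at 8.0 min
3. part of the left-handed substrate and right-handed substrate charged together that has reacted at 8.0 min

Climb the ladder from the opening. The north run's first reading, at 0.500 min, gives a pace of 0.211 /min on the log left. Its readings from 2.50 min on average a log left of 0.310, and at the opening pace that takes 1.47 min. So the early time, 25 s, falls before this north-run stop. The next rung is slower: at that pace the racemate's half-life is 3.29 min, and the north run's readings level off sooner, with 73.3 % of the racemate left as read. The asked 8.0 min lies past both north-run times, so I expect the flask on a plateau as well.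

Now read the plateaus. The north-west run, from 4.00 min on, holds a log left of 0.155. Pool the two runs, which share their racemate and catalyst charges with the flask, into the stopping yield: the plateau log left per molar of coupling partner charged, with those charges held, read as 2.67 /M. For the flask this gives 0.214, so I commit to 19.2 % reacted.

The forecast says 53 % excess at 25 s, 49 % excess at 8.0 min and 21.5 % reacted, and holds that “the catalyst evidently dies”. Its conversion stands above mine.

The flask gives 47.2 % excess at 25 s, 45.6 % excess at 8.0 min and 19.6 % reacted. At 8.00 min the flask holds 0.121 % of the catalyst charged as free catalyst, while 80 % of the left-handed substrate charged remains. Its log left is 0.218, where the stopping yield gave 0.214.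

    coupling partner → decomposed reagent (k = 0.00320 /s)
    coupling partner + free catalyst + right-handed substrate → free catalyst + right-handed product (k = 450 /M²/s)
    left-handed substrate ⇌ right-handed substrate (k = 0.00340 /s)
    free catalyst → spent catalyst (k = 0.0140 /s)
    coupling partner + free catalyst + left-handed substrate → free catalyst + left-handed product (k = 1300 /M²/s)

Take the neighbour flask with 0.32 M of coupling partner, other charges and time held. The stopping yield gives a log left of 0.855, so 57.5 % reacted. In the computed neighbour flask, 56.6 % of the racemate has reacted at 8.0 min.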